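The dihydrofuran ring is cut at O1–C2 and at C2–C3. C2, the carbon that carries ring B, is a lone carbon held between the phenolic oxygen O1 and the benzylic carbon C3 of ring A. Ring A can therefore serve as a four-atom ortho-quinone methide and C2 as a one-carbon ylide partner. One [4+1] operation joins both halves, closes the heterocycle and sets C2 and C3, trans to each other, with the absolute sense taken from a twofold-symmetric thiolane. Its precursors are a racemic 2-(1-tosylethyl)phenol with bromine at the future C5 and a chiral veratryl thiolanium salt. The bromide later takes up an (R)-lactate unit, and chelation-controlled reduction gives the anti diol.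

Key step: step 6

Numbering: benzofuran numbering O1, C2, C3, C3a, C4 to C7, C7a. Ring A is the benzo ring and ring B the 3,4-dimethoxyphenyl group. The side chain on C5 is C1'(OH)–C2'(OH)–C3'. The target is (2S,3S,1'S,2'R): a trans ring and an anti (erythro) diol.

Assumption: the ylide is taken to react as in the model for aldehyde epoxidation with 2,5-dimethylthiolane benzylides, with the aryl group turned away from the thiolane and bond formation on the face remote from the cis methyl group. Worked through for the quinone methide, this predicts (2S) from the (2S,5S) sulfide. The descriptor cannot be carried over from diaryl oxiranes, because an oxirane carbon outranks aryl whereas C3 ranks below ring B. The (2S,5S) salt, made from (2R,5R)-hexane-2,5-diol, is therefore used. If the sense proves opposite, the equally available enantiomeric diol goes through the same three steps.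

**Branch A: quinone methide precursor**

Step 1
Reactants: 1 5-bromo-2-hydroxy-3-methoxybenzaldehyde
Product: 2 racemic 4-bromo-2-(1-hydroxyethyl)-6-methoxyphenol
Conditions: MeMgBr (2.5 equiv), THF, 0 °C to rt; aq NH4Cl
Reagents that add atoms: methylmagnesium bromide, C[Mg]Br
Why: Grignard 1,2-addition to the aldehyde, after the first equivalent has deprotonated the phenol, should be clean because MeMgBr does not exchange with the aryl bromide, and the carbinol centre forms as a racemate, which is harmless since step 6 erases it.

Step 2
Reactants: 2 racemic 4-bromo-2-(1-hydroxyethyl)-6-methoxyphenol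
Product: 3 racemic 4-bromo-2-methoxy-6-[1-(4-methylphenylsulfonyl)ethyl]phenol
Conditions: p-TolSO2H (1.5 equiv), CH2Cl2, rt
Reagents that add atoms: p-toluenesulfinic acid, Cc1ccc(cc1)S(=O)O
Why: Acid-promoted SN1-type benzylic substitution, in which the sulfinic acid ionises the ortho-hydroxybenzylic alcohol and its soft sulfur captures the cation, is the standard entry to 2-(1-sulfonylalkyl)phenols, and the sulfone is racemic by design.

**Branch B: chiral sulfonium salt**

Step 3
Reactants: 4 (2R,5R)-hexane-2,5-diol
Product: 5 (2R,5R)-hexane-2,5-diyl dimethanesulfonate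
Conditions: MsCl, Et3N, CH2Cl2, −20 to 0 °C
Reagents that add atoms: methanesulfonyl chloride, CS(=O)(=O)Cl
Why: Sulfonate ester formation takes place at oxygen only, so both carbinol centres keep the (R) configuration.

Step 4
Reactants: 5 (2R,5R)-hexane-2,5-diyl dimethanesulfonate
Product: 6 (2S,5S)-2,5-dimethylthiolane
Conditions: Na2S·9H2O, EtOH, rt; distillation
Reagents that add atoms: sodium sulfide, [Na+].[Na+].[S-2]
Why: Twofold SN2 substitution by sulfide, the second one an intramolecular 5-exo-tet closure, inverts both centres and so turns the (R,R) dimesylate into the (S,S) thiolane.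

Step 5
Reactants: 6 (2S,5S)-2,5-dimethylthiolane; 7 3,4-dimethoxybenzyl bromide
Product: 8 (2S,5S)-1-(3,4-dimethoxybenzyl)-2,5-dimethylthiolan-1-ium tetrafluoroborate
Conditions: AgBF4, CH2Cl2, 0 °C to rt, dark; filtration, precipitation with Et2O
Reagents that add atoms: silver tetrafluoroborate, [Ag+].F[B-](F)(F)F
Why: S-Alkylation of the sulfide by the very reactive benzylic bromide (SN2) is made irreversible by precipitation of AgBr and by the non-nucleophilic counter-ion, and because the two lone pairs of the twofold-symmetric sulfide are equivalent only one salt can form.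

**Union**

Step 6
Reactants: 3 racemic 4-bromo-2-methoxy-6-[1-(4-methylphenylsulfonyl)ethyl]phenol; 8 (2S,5S)-1-(3,4-dimethoxybenzyl)-2,5-dimethylthiolan-1-ium tetrafluoroborate
Product: 12 (2S,3S)-5-bromo-2-(3,4-dimethoxyphenyl)-7-methoxy-3-methyl-2,3-dihydrobenzofuran, via ortho-quinone methide 9 (not isolated), via sulfonium benzylide 10 (not isolated), via betaine 11 (not isolated)
Conditions: 8 (1.4 equiv), KN(SiMe3)2 (2.4 equiv, added last), THF, −78 °C, then slowly to 0 °C; aq NH4Cl
Reagents that add atoms: none
Why: Proposed new method: KN(SiMe3)2 converts 3 into its phenoxide and 8 into benzylide 10 at −78 °C; on warming the phenoxide expels p-toluenesulfinate (1,4-elimination) to release 9, the ylide carbon adds to the exocyclic carbon of 9 (C2–C3 bond, ring A rearomatises) to give betaine 11, and the phenoxide of 11 displaces the thiolane (O1–C2 bond). The closest known reactions are the trans-selective [4+1] annulation of sulfone-derived ortho-quinone methides with carbonyl-stabilised sulfur ylides, its variant with chiral ammonium ylides, and aldehyde epoxidation with benzylides of 2,5-dimethylthiolane; what is new is a chiral semi-stabilised benzylide acting on an alkyl-substituted ortho-quinone methide. The dihydrofuran ring closes in the 5-exo-tet mode, an intramolecular SN2 reaction with inversion at C2. C2 is controlled by the sulfide: sulfur is not stereogenic, so a single ylide exists, ring B turns away from the thiolane, the ring methyl group cis to the ylide carbon shields one face, C3 therefore bonds to the open face, and inversion on closure should give (2S). C3 is set relative to C2 in the same C–C bond formation, because the E-configured 9 should approach with its methyl group away from ring B and from the sulfonium group, which leads to the betaine that closes to the trans ring. The step needs addition to be faster than tautomerisation of 9 to the vinylphenol and than O-benzylation of the phenoxide by 8; this is secured by converting 8 fully into the nucleophilic ylide, kept in excess, before 9 is set free, by the gradual thermal release of 9, and by the bromine substituent, which sharpens the acceptor character of the exocyclic carbon.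

**Branch C: lactate unit**

Step 7
Reactants: 13 methyl (R)-lactate
Product: 14 methyl (R)-2-(tert-butyldimethylsilyloxy)propanoate
Conditions: TBSCl, imidazole, DMF, 0 °C to rt
Reagents that add atoms: tert-butyldimethylsilyl chloride, CC(C)(C)[Si](C)(C)Cl
Why: Imidazole-promoted O-silylation does not touch the stereocentre and masks the hydroxy group against the organometallic reagents of steps 8 and 9.

Step 8
Reactants: 14 methyl (R)-2-(tert-butyldimethylsilyloxy)propanoate
Product: 15 (R)-2-(tert-butyldimethylsilyloxy)-N-methoxy-N-methylpropanamide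
Conditions: MeNH(OMe)·HCl (1.5 equiv), i-PrMgCl (3 equiv), THF, −20 to 0 °C; aq NH4Cl
Reagents that add atoms: N,O-dimethylhydroxylamine hydrochloride, CNOC.Cl
Why: Weinreb amide formation by aminolysis of the ester with the magnesium amide made in the flask runs below 0 °C without enolisation, so the (R) centre is kept.

**End game**

Step 9
Reactants: 12 (2S,3S)-5-bromo-2-(3,4-dimethoxyphenyl)-7-methoxy-3-methyl-2,3-dihydrobenzofuran; 15 (R)-2-(tert-butyldimethylsilyloxy)-N-methoxy-N-methylpropanamide
Product: 18 (R)-2-(tert-butyldimethylsilyloxy)-1-[(2S,3S)-2-(3,4-dimethoxyphenyl)-7-methoxy-3-methyl-2,3-dihydrobenzofuran-5-yl]propan-1-one, via aryllithium 16 (not isolated), via lithium hemiaminal chelate 17 (not isolated)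
Conditions: n-BuLi (1.05 equiv), THF, −78 °C; then 15 (1.3 equiv), −78 to −20 °C; aq NH4Cl
Reagents that add atoms: none
Why: Bromine–lithium exchange outruns deprotonation at −78 °C, and the Weinreb ketone synthesis stops at chelate 17 until the quench, which excludes double addition and leaves C2, C3 and C2' untouched.

Step 10
Reactants: 18 (R)-2-(tert-butyldimethylsilyloxy)-1-[(2S,3S)-2-(3,4-dimethoxyphenyl)-7-methoxy-3-methyl-2,3-dihydrobenzofuran-5-yl]propan-1-one
Product: 19 (R)-1-[(2S,3S)-2-(3,4-dimethoxyphenyl)-7-methoxy-3-methyl-2,3-dihydrobenzofuran-5-yl]-2-hydroxypropan-1-one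
Conditions: HF·pyridine, pyridine, THF, 0 °C to rt
Reagents that add atoms: none
Why: Fluoride-induced desilylation in a weakly acidic medium avoids the enolisation of the aryl ketol that a basic fluoride source could cause, and it is placed at the ketone stage because no acid-labile para-alkoxybenzylic alcohol is present yet.

Step 11
Reactants: 19 (R)-1-[(2S,3S)-2-(3,4-dimethoxyphenyl)-7-methoxy-3-methyl-2,3-dihydrobenzofuran-5-yl]-2-hydroxypropan-1-one
Product: 20 (1S,2R)-1-[(2S,3S)-2-(3,4-dimethoxyphenyl)-7-methoxy-3-methyl-2,3-dihydrobenzofuran-5-yl]propane-1,2-diol (target)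
Conditions: Zn(BH4)2 (Et2O stock solution), Et2O/CH2Cl2, −30 to 0 °C; water
Reagents that add atoms: none
Why: Chelation-controlled reduction (Cram chelate model): divalent zinc ties the carbonyl and hydroxy oxygens into a five-membered chelate and hydride enters from the side of the C2' hydrogen rather than the C2' methyl group, which should set C1' as (S), anti to the (R) carbinol.

**Compound list**

1 | 5-bromo-2-hydroxy-3-methoxybenzaldehyde | COc1cc(Br)cc(C=O)c1O | starting material
2 | racemic 4-bromo-2-(1-hydroxyethyl)-6-methoxyphenol | COc1cc(Br)cc(C(C)O)c1O | intermediate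
3 | racemic 4-bromo-2-methoxy-6-[1-(4-methylphenylsulfonyl)ethyl]phenol | Cc1ccc(cc1)S(=O)(=O)C(C)c1cc(Br)cc(OC)c1O | intermediate
4 | (2R,5R)-hexane-2,5-diol | C[C@@H](O)CC[C@@H](C)O | starting material
5 | (2R,5R)-hexane-2,5-diyl dimethanesulfonate | C[C@@H](OS(C)(=O)=O)CC[C@@H](C)OS(C)(=O)=O | intermediate
6 | (2S,5S)-2,5-dimethylthiolane | C[C@H]1CC[C@H](C)S1 | intermediate
7 | 3,4-dimethoxybenzyl bromide | COc1ccc(CBr)cc1OC | starting material
8 | (2S,5S)-1-(3,4-dimethoxybenzyl)-2,5-dimethylthiolan-1-ium tetrafluoroborate | C[C@H]1CC[C@H](C)[S+]1Cc1ccc(OC)c(OC)c1.F[B-](F)(F)F | intermediate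
9 | (6E)-4-bromo-6-ethylidene-2-methoxycyclohexa-2,4-dien-1-one (ortho-quinone methide, not isolated) | C/C=C1\C=C(Br)C=C(OC)C1=O | intermediate
10 | (2S,5S)-2,5-dimethylthiolan-1-ium-1-yl (3,4-dimethoxyphenyl)methanide (sulfonium benzylide, not isolated) | C[C@H]1CC[C@H](C)[S+]1[CH-]c1ccc(OC)c(OC)c1 | intermediate
11 | betaine: 4-bromo-2-[(1R,2S)-1-(3,4-dimethoxyphenyl)-1-((2S,5S)-2,5-dimethylthiolan-1-ium-1-yl)propan-2-yl]-6-methoxyphenolate (not isolated) | [O-]c1c(OC)cc(Br)cc1[C@H](C)[C@H](c1ccc(OC)c(OC)c1)[S+]1[C@@H](C)CC[C@@H]1C | intermediate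
12 | (2S,3S)-5-bromo-2-(3,4-dimethoxyphenyl)-7-methoxy-3-methyl-2,3-dihydrobenzofuran | COc1ccc([C@H]2Oc3c(OC)cc(Br)cc3[C@@H]2C)cc1OC | intermediate
13 | methyl (R)-lactate | C[C@@H](O)C(=O)OC | starting material
14 | methyl (R)-2-(tert-butyldimethylsilyloxy)propanoate | C[C@@H](O[Si](C)(C)C(C)(C)C)C(=O)OC | intermediate
15 | (R)-2-(tert-butyldimethylsilyloxy)-N-methoxy-N-methylpropanamide | C[C@@H](O[Si](C)(C)C(C)(C)C)C(=O)N(C)OC | intermediate
16 | [(2S,3S)-2-(3,4-dimethoxyphenyl)-7-methoxy-3-methyl-2,3-dihydrobenzofuran-5-yl]lithium (not isolated) | COc1ccc([C@H]2Oc3c(OC)cc([Li])cc3[C@@H]2C)cc1OC | intermediate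
17 | lithium hemiaminal chelate from 16 and 15, C1' configuration undefined (not isolated) | COc1ccc([C@H]2Oc3c(OC)cc(C(O[Li])(N(C)OC)[C@@H](C)O[Si](C)(C)C(C)(C)C)cc3[C@@H]2C)cc1OC | intermediate
18 | (R)-2-(tert-butyldimethylsilyloxy)-1-[(2S,3S)-2-(3,4-dimethoxyphenyl)-7-methoxy-3-methyl-2,3-dihydrobenzofuran-5-yl]propan-1-one | COc1ccc([C@H]2Oc3c(OC)cc(C(=O)[C@@H](C)O[Si](C)(C)C(C)(C)C)cc3[C@@H]2C)cc1OC | intermediate
19 | (R)-1-[(2S,3S)-2-(3,4-dimethoxyphenyl)-7-methoxy-3-methyl-2,3-dihydrobenzofuran-5-yl]-2-hydroxypropan-1-one | COc1ccc([C@H]2Oc3c(OC)cc(C(=O)[C@@H](C)O)cc3[C@@H]2C)cc1OC | intermediate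
20 | (1S,2R)-1-[(2S,3S)-2-(3,4-dimethoxyphenyl)-7-methoxy-3-methyl-2,3-dihydrobenzofuran-5-yl]propane-1,2-diol | COc1ccc([C@H]2Oc3c(OC)cc([C@H](O)[C@@H](C)O)cc3[C@@H]2C)cc1OC | target

Total step count: 11.
Longest linear sequence: 7 steps (4 → 5 → 6 → 8 → 12 → 18 → 19 → 20).

**Steps most likely to fail**

Step 6 (new method).
- **Risk:** The chiral ylide may discriminate poorly between its two faces. The veratrylic C–S bond of the betaine may also ionise before closure. Either process lowers the enantiomeric purity. Tautomerisation of the quinone methide would cost material.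
- **Fallback:** This uses known chemistry and replaces induction with resolution through the lactate stereocentre. It sets out from 3 and 7 and returns at 18. Compound 7, tetrahydrothiophene and AgBF4 give the achiral salt 1-(3,4-dimethoxybenzyl)thiolan-1-ium tetrafluoroborate F1. F1 and 3 undergo the known racemic, trans-selective annulation under the conditions of step 6 to give the racemic trans bromide F2. F2 is lithiated and acylated with enantiopure 15 as in step 9, which gives 18 together with its (2R,3R) ring diastereomer F3. The two are diastereomers and are separated by chromatography or crystallisation.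

Step 11.
- **Risk:** Incomplete chelation of the ketol would let open-chain attack compete, which means poor facial selectivity at C1'.
- **Fallback:** Substrate control is replaced by catalyst control. The fallback sets out from 19 and returns at 20. Asymmetric transfer hydrogenation with RuCl(p-cymene)[(R,R)-TsDPEN] in HCO2H/Et3N belongs to a catalyst class known to turn 1-aryl-2-hydroxypropan-1-ones into anti diols. It should deliver hydride to the same carbonyl face. No new compound is made.

Step 10.
- **Risk:** Once the silyl group is lost, enolisation of the aryl ketol could erode the C2' configuration or transpose the ketol.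
- **Fallback:** The ketol is avoided and C1' is set during C–C bond formation. The fallback sets out from 12 and 15 and returns at 20. Compound 15 is reduced with i-Bu2AlH (THF, −78 °C) to (R)-2-(tert-butyldimethylsilyloxy)propanal F4. Aryllithium 16, made from 12 as in step 9, adds to F4 under Felkin–Anh (non-chelation) control to give the anti alcohol (1S,2R)-2-(tert-butyldimethylsilyloxy)-1-[(2S,3S)-2-(3,4-dimethoxyphenyl)-7-methoxy-3-methyl-2,3-dihydrobenzofuran-5-yl]propan-1-ol F5. The minor syn isomer is removed by chromatography. Bu4NF in THF, harmless to the diol, then frees 20.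

**Further compounds**

F1 | step 6 | 1-(3,4-dimethoxybenzyl)thiolan-1-ium tetrafluoroborate | COc1ccc(C[S+]2CCCC2)cc1OC.F[B-](F)(F)F
F2 | step 6 | racemic trans-5-bromo-2-(3,4-dimethoxyphenyl)-7-methoxy-3-methyl-2,3-dihydrobenzofuran (12 plus its (2R,3R) enantiomer; the SMILES shows the latter) | COc1ccc([C@@H]2Oc3c(OC)cc(Br)cc3[C@H]2C)cc1OC
F3 | step 6 | (R)-2-(tert-butyldimethylsilyloxy)-1-[(2R,3R)-2-(3,4-dimethoxyphenyl)-7-methoxy-3-methyl-2,3-dihydrobenzofuran-5-yl]propan-1-one | COc1ccc([C@@H]2Oc3c(OC)cc(C(=O)[C@@H](C)O[Si](C)(C)C(C)(C)C)cc3[C@H]2C)cc1OC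
F0 | step 11 | none | none
F4 | step 10 | (R)-2-(tert-butyldimethylsilyloxy)propanal | C[C@@H](O[Si](C)(C)C(C)(C)C)C=O
F5 | step 10 | (1S,2R)-2-(tert-butyldimethylsilyloxy)-1-[(2S,3S)-2-(3,4-dimethoxyphenyl)-7-methoxy-3-methyl-2,3-dihydrobenzofuran-5-yl]propan-1-ol | COc1ccc([C@H]2Oc3c(OC)cc([C@H](O)[C@@H](C)O[Si](C)(C)C(C)(C)C)cc3[C@@H]2C)cc1OC
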